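**Retrosynthetic overview**
1. 23 ⇒ 15 + 20 (step 9): oxirane-to-oxolane ring expansion through a 1-oxoniabicyclo[3.1.0]hexane ion. It makes O–C6 and C10–O(acyl) in one operation, without protecting groups.
2. 15 ⇒ 14 ⇒ 13: hydroxyl-directed epoxidation of a Z-homoallylic chlorohydrin, with the Z-olefin coming from the alkyne.
3. 13 ⇒ 5 + 11 (C8–C9, acetylide plus epoxide). 5 ⇒ 1 + 3 (C7–C8) after α-chlorination of heptanal. 11 ⇒ 6 + 7 (C14–C15).
4. 20 ⇒ 19 + CO + H2O. 19 ⇒ 16 + 17 (alkyl–alkyl coupling).
5. Ring order: terminal oxirane (made in step 2, opened in step 4), then the C9–C10 oxirane (step 6), then the oxolane last (step 9).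

Assumption: the SMILES is taken as drawn, which is (6S,7S,9R,10R) in chain numbering. C1–C5 is the pentyl group, C6 and C9 are the ring carbons on oxygen, C7 is the carbinol, C10 is the ester carbon and C18=C19 is the vinyl group. This numbering is used throughout.

**Step 1**
Reactants: 1 heptanal
Product: 2 (2R)-2-chloroheptanal
Conditions: NCS (1.3 equiv), (2S,5S)-2,5-diphenylpyrrolidine (10 mol %), CH2Cl2, 0 °C to rt; pentane/silica plug, used at once
Reagents that add atoms: N-chlorosuccinimide, O=C1CCC(=O)N1Cl
Why: Organocatalytic enamine α-chlorination of a linear aldehyde, in which the C2-symmetric amine blocks one face of the E-enamine so that chlorine is delivered to the other face and C6 is set as R (above 90% ee is usual, and the antipodal amine gives the S series).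

**Step 2**
Reactants: 2 (2R)-2-chloroheptanal; 3 diiodomethane
Product: 5 (2S)-2-[(1R)-1-chlorohexyl]oxirane, via lithium iodohydrin alkoxide 4 (not isolated)
Conditions: 3 (1.3 equiv), MeLi·LiBr (1.25 equiv, added slowly to 2 + 3), THF/Et2O, −78 °C, 1 h, then to 20 °C
Reagents that add atoms: none
Why: In situ halomethyllithium addition followed by Williamson-type closure, in which iodine–lithium exchange outruns carbonyl attack by MeLi, ICH2Li adds at −78 °C under Cornforth (polar Felkin–Anh) control to give the 1,2-anti chlorohydrin alkoxide (sets C7), and on warming the alkoxide expels the much better primary iodide rather than the secondary chloride.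

**Step 3**
Reactants: 6 5-bromopent-1-ene; 7 6-bromohex-1-yne
Product: 11 undec-1-en-10-yne, via pent-4-enylmagnesium bromide 8 (not isolated), via bromomagnesium 6-bromohexynide 9 (not isolated), via bromomagnesium undecenynide 10 (not isolated)
Conditions: 6 (2.3 equiv), Mg, THF, rt; then 7 (1.0 equiv), Li2CuCl4 (3 mol %), THF, −20 to 0 °C; aq NH4Cl
Reagents that add atoms: none
Why: Kochi-type copper-catalysed alkyl–alkyl coupling of a Grignard reagent with a primary bromide, in which the first equivalent only deprotonates the alkyne to an inert magnesium acetylide (a harmless dummy ligand on copper) and the second forms the C14–C15 bond, with no stereocentre involved.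

**Step 4**
Reactants: 11 undec-1-en-10-yne; 5 (2S)-2-[(1R)-1-chlorohexyl]oxirane
Product: 13 (6R,7S)-6-chlorononadec-18-en-9-yn-7-ol, via lithium undecenynide 12 (not isolated)
Conditions: 11 (1.3 equiv), n-BuLi (1.25 equiv), THF, −78 °C; BF3·OEt2 (1.3 equiv); then 5, −78 °C, 2 h; aq NH4Cl
Reagents that add atoms: none
Why: Yamaguchi–Hirao BF3-assisted SN2 opening of a terminal epoxide by a lithium acetylide at the unsubstituted carbon C8, well proven on epichlorohydrin-type substrates, where the boron-bound alkoxide does not displace the neighbouring chloride at −78 °C and C6 and C7 are untouched.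

**Step 5**
Reactants: 13 (6R,7S)-6-chlorononadec-18-en-9-yn-7-ol
Product: 14 (6R,7S,9Z)-6-chlorononadeca-9,18-dien-7-ol
Conditions: H2 (1 atm, stopped at 1.0 equiv uptake), 5% Pd/CaCO3–Pb(OAc)2, quinoline (0.2 equiv), hexane/EtOAc, 0 °C
Reagents that add atoms: none
Why: Lindlar-type syn semi-hydrogenation, in which the alkyne binds to the lead- and quinoline-poisoned palladium surface far more strongly than the monosubstituted alkene, so stopping at one equivalent of hydrogen gives the Z-olefin with the vinyl group, the chloride and both stereocentres intact.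

**Step 6**
Reactants: 14 (6R,7S,9Z)-6-chlorononadeca-9,18-dien-7-ol
Product: 15 (2S,3R)-3-chloro-1-[(2R,3S)-3-(non-8-en-1-yl)oxiran-2-yl]octan-2-ol
Conditions: VO(acac)2 (3 mol %), t-BuOOH (5.5 M in decane, 1.3 equiv), CH2Cl2, 0 °C to rt
Reagents that add atoms: tert-butyl hydroperoxide, CC(C)(C)OO
Why: Hydroxyl-directed vanadium-catalysed epoxidation of a homoallylic alcohol, in which the vanadate ester of the C7 alcohol delivers oxygen through a chair-like transition state with the chlorohexyl group equatorial and the allylic 1,3-strain of the Z-olefin minimised, giving the 7,9-syn cis-epoxide (sets C9 as R and C10 as S) and leaving the remote vinyl group alone.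

**Step 7**
Reactants: 16 oct-1-ene; 17 7-bromohept-1-ene
Product: 19 pentadec-1-ene, via B-octyl-9-BBN 18 (not isolated)
Conditions: 16 (1.1 equiv), 9-BBN-H (0.5 M in THF, 1.05 equiv), rt, 3 h; then 17 (1.0 equiv), Pd(OAc)2 (4 mol %), PCy3 (8 mol %), K3PO4·H2O (1.2 equiv), THF, rt, 18 h
Reagents that add atoms: none
Why: Anti-Markovnikov hydroboration followed by B-alkyl Suzuki–Miyaura alkyl–alkyl coupling, in which bulky electron-rich PCy3 lets zerovalent palladium insert into the primary carbon–bromine bond and couple faster than β-hydride elimination, and the vinyl group of 17 is spared because no boron hydride is left (no stereocentre).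

**Step 8**
Reactants: 19 pentadec-1-ene
Product: 20 hexadecanoic acid
Conditions: Pd(OAc)2 (0.5 mol %), 1,2-bis(di-tert-butylphosphinomethyl)benzene (2 mol %), CH3SO3H (4 mol %), CO (40 bar), H2O (5 equiv), 1,4-dioxane, 100 °C
Reagents that add atoms: carbon monoxide, [C-]#[O+]; water, O
Why: Palladium hydride-catalysed hydroxycarbonylation (Reppe type), in which the bulky chelating diphosphine enforces carbonylation at the chain terminus (linear to branched above 95:5) and funnels any isomerised olefin to the same linear acid (no stereocentre).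

**Step 9**
Reactants: 15 (2S,3R)-3-chloro-1-[(2R,3S)-3-(non-8-en-1-yl)oxiran-2-yl]octan-2-ol; 20 hexadecanoic acid
Product: 23 (1R)-1-[(2R,4S,5S)-4-hydroxy-5-pentyloxolan-2-yl]dec-9-en-1-yl hexadecanoate (target), via silver hexadecanoate 21 (not isolated), via bicyclic epoxonium hexadecanoate 22 (not isolated)
Conditions: 20 (2.2 equiv), Ag2O (1.1 equiv), 4 Å sieves, toluene, 40 °C, dark, 1 h; then 15 (1.0 equiv), 70 °C, dark
Reagents that add atoms: none
Why: Proposed new method: halophilic monovalent silver, which leaves the oxirane itself alone, pulls chloride from C6 while the oxirane oxygen held five atoms away attacks C6 from the rear (inversion, 6R chloride to 6S ether) to give the 1-oxoniabicyclo[3.1.0]hexane ion 22, whose paired carboxylate opens the strained three-membered ring at the exocyclic and less hindered C10 with inversion (10S to 10R) while the C9–O bond is kept, so the oxirane is expanded to the 2,5-trans oxolane and the ester lands only on the C10 oxygen with the trans-disposed C7 hydroxyl left free; the closest known reaction types are the AgOSO2CF3/Ag2O-promoted etherification of chlorodiols to 3-hydroxyoxolanes, the halonium-triggered opening of epoxides with capture of the oxonium ion by an added carboxylic acid, and the Zn(OAc)2-mediated ring-size rearrangement of cyclic ether sulfonates through bicyclic oxonium ions.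

**Compound list**
1 | heptanal | CCCCCCC=O | starting material
2 | (2R)-2-chloroheptanal | CCCCC[C@@H](Cl)C=O | intermediate
3 | diiodomethane | ICI | starting material
4 | lithium (2R,3R)-3-chloro-1-iodooctan-2-olate (lithium iodohydrin alkoxide) | CCCCC[C@@H](Cl)[C@@H]([O-])CI.[Li+] | intermediate
5 | (2S)-2-[(1R)-1-chlorohexyl]oxirane | CCCCC[C@@H](Cl)[C@@H]1CO1 | intermediate
6 | 5-bromopent-1-ene | C=CCCCBr | starting material
7 | 6-bromohex-1-yne | C#CCCCCBr | starting material
8 | pent-4-enylmagnesium bromide | C=CCCC[Mg]Br | intermediate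
9 | (6-bromohex-1-yn-1-yl)magnesium bromide (bromomagnesium 6-bromohexynide) | Br[Mg]C#CCCCCBr | intermediate
10 | (undec-10-en-1-yn-1-yl)magnesium bromide (bromomagnesium undecenynide) | C=CCCCCCCCC#C[Mg]Br | intermediate
11 | undec-1-en-10-yne | C=CCCCCCCCC#C | intermediate
12 | (undec-10-en-1-yn-1-yl)lithium (lithium undecenynide) | C=CCCCCCCCC#C[Li] | intermediate
13 | (6R,7S)-6-chlorononadec-18-en-9-yn-7-ol | C=CCCCCCCCC#CC[C@H](O)[C@H](Cl)CCCCC | intermediate
14 | (6R,7S,9Z)-6-chlorononadeca-9,18-dien-7-ol | C=CCCCCCCC/C=C\C[C@H](O)[C@H](Cl)CCCCC | intermediate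
15 | (2S,3R)-3-chloro-1-[(2R,3S)-3-(non-8-en-1-yl)oxiran-2-yl]octan-2-ol (cis-epoxide, 6R,7S,9R,10S in chain numbering) | C=CCCCCCCC[C@@H]1O[C@@H]1C[C@H](O)[C@H](Cl)CCCCC | intermediate
16 | oct-1-ene | C=CCCCCCC | starting material
17 | 7-bromohept-1-ene | C=CCCCCCBr | starting material
18 | 9-octyl-9-borabicyclo[3.3.1]nonane (B-octyl-9-BBN) | CCCCCCCCB1C2CCCC1CCC2 | intermediate
19 | pentadec-1-ene | C=CCCCCCCCCCCCCC | intermediate
20 | hexadecanoic (palmitic) acid | CCCCCCCCCCCCCCCC(=O)O | intermediate
21 | silver hexadecanoate | CCCCCCCCCCCCCCCC(=O)[O-].[Ag+] | intermediate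
22 | (2S,3S,5R,6S)-3-hydroxy-6-(non-8-en-1-yl)-2-pentyl-1-oxoniabicyclo[3.1.0]hexane hexadecanoate (bicyclic epoxonium hexadecanoate) | C=CCCCCCCC[C@H]1[C@H]2C[C@H](O)[C@H](CCCCC)[O+]12.CCCCCCCCCCCCCCCC(=O)[O-] | intermediate
23 | (1R)-1-[(2R,4S,5S)-4-hydroxy-5-pentyloxolan-2-yl]dec-9-en-1-yl hexadecanoate | C=CCCCCCCC[C@@H](OC(=O)CCCCCCCCCCCCCCC)[C@H]1C[C@H](O)[C@H](CCCCC)O1 | target

**Total step count:** 9.
**Longest linear sequence:** 6 steps (1, 2, 4, 5, 6, 9).

**Three steps most likely to fail**

**Step 9 (the proposed new step).**
- Silver may be too weak to ionise a β-hydroxy secondary chloride when only an oxirane oxygen is pushing.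
- The C7 hydroxyl may close to a 6,7-epoxide instead.
- Part of the carboxylate may attack C9 and give the six-membered ether.

The fallback sets out from 15 and comes back at 23, and it uses known chemistry. Epoxy alcohol 15 is opened with 20 and Ti(OiPr)4 (CH2Cl2, rt). The titanium chelate to the C7 hydroxyl steers the acid to the distal C10 with inversion, giving (6R,7S,9R,10R)-6-chloro-7,9-dihydroxynonadec-18-en-10-yl hexadecanoate F1. Any C9 regioisomer is removed by chromatography. F1 is then closed with AgOSO2CF3/Ag2O in THF, the established silver-promoted etherification of chlorodiols. The C9 hydroxyl displaces the C6 chloride with inversion and gives 23.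

**Step 2.**
- The carbenoid is short-lived.
- Aldehyde 2 can racemise.
- The anti/syn ratio with so small a nucleophile may be modest.

The fallback sets out from 2 and comes back at 5. Thioanisole is lithiated (n-BuLi, DABCO, THF, 0 °C) to phenylthiomethyllithium F2. F2 adds to 2 at −78 °C with the same Cornforth preference and gives the bench-stable (2S,3R)-3-chloro-1-(phenylsulfanyl)octan-2-ol F3, on which the minor syn isomer can be removed. S-Methylation with Me3OBF4 (CH2Cl2) gives [(2S,3R)-3-chloro-2-hydroxyoctyl](methyl)phenylsulfonium tetrafluoroborate F4. Cold aqueous NaOH/CH2Cl2 closes F4 to 5, because the sulfonium group leaves much faster than the secondary chloride.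

**Step 5.**
- The vinyl group may be partly hydrogenated or isomerised before the alkyne is consumed.

The fallback sets out from 5, together with Grignard reagent 8 made as in step 3. It comes back at 14 and bypasses 13. Reagent 8 is coupled with excess 1,4-dibromobutane (Li2CuCl4, THF, 0 °C) to give 9-bromonon-1-ene F5. Magnesium converts F5 into non-8-enylmagnesium bromide F6. CuBr·SMe2 (Et2O, −35 °C) converts F6 into non-8-enylcopper F7. Syn-carbocupration of acetylene (−25 °C) then gives (1Z)-undeca-1,10-dienylcopper F8 with complete Z geometry. F8, assisted by BF3·OEt2, opens epoxide 5 at C8 (−50 °C, cold NH4Cl quench). This delivers 14 with the Z-olefin already in place, so no hydrogenation is run in the presence of the vinyl group.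

**Further compounds**
F1 | step 9 | (6R,7S,9R,10R)-6-chloro-7,9-dihydroxynonadec-18-en-10-yl hexadecanoate | C=CCCCCCCC[C@@H](OC(=O)CCCCCCCCCCCCCCC)[C@H](O)C[C@H](O)[C@H](Cl)CCCCC
F2 | step 2 | phenylthiomethyllithium | [Li]CSc1ccccc1
F3 | step 2 | (2S,3R)-3-chloro-1-(phenylsulfanyl)octan-2-ol | CCCCC[C@@H](Cl)[C@@H](O)CSc1ccccc1
F4 | step 2 | [(2S,3R)-3-chloro-2-hydroxyoctyl](methyl)phenylsulfonium tetrafluoroborate | CCCCC[C@@H](Cl)[C@@H](O)C[S+](C)c1ccccc1.F[B-](F)(F)F
F5 | step 5 | 9-bromonon-1-ene | C=CCCCCCCCBr
F6 | step 5 | non-8-enylmagnesium bromide | C=CCCCCCCC[Mg]Br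
F7 | step 5 | non-8-enylcopper | C=CCCCCCCC[Cu]
F8 | step 5 | (1Z)-undeca-1,10-dienylcopper | C=CCCCCCCC/C=C\[Cu]
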